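**Plan**

1. Numbering (labdane): ring A = C1–C5, C10; ring B = C5–C10; C17 on C8, C18/C19 on C4, C20 on C10, chain C11–C16. The target is the ent-labdane with C20, C17 and C11 on one face of ring B and H-5, 6-OH, 8-OH and H-9 on the other.
2. Cuts: C12–C13 (B-alkyl Suzuki coupling with an E-enol triflate); C6 carbinol back to the ketone; ring B at C7–C8 and C9–C10 in one retro-[4+2]; C11 vinyl back to an ester. Ring A is bought (β-cyclocitral).
3. Enabling feature: the oxygens on C6 and C8 stand 1,3 on ring B across C7. The dienol ether of the C6 ketone (C7=C6–C5=C10, the C5=C10 bond lying in ring A) and the enol ether of an acetoacetate (C8=C9, carrying C17 and C11) can therefore hang on one silicon atom and close in a type 2 intramolecular Diels–Alder reaction to a 2,4-dioxa-3-silabicyclo[3.3.1]nonene that holds ring B.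
4. Forward order: ring A → methyl ketone → O6–Si–O8 tether → ring B (C7–C8 and C9–C10) → C11 ester to vinyl → tether off (C6 ketone, 8-OH) → C6 carbinol → side chain.
5. Stereochemistry in the key step: the tether forces O8 endo, so C17 is exo and cis to the inside methyl C20 (sets C8); the E-enol ether puts C11 on the side of C17 (sets C9). The absolute configuration comes from separating the (−)-menthyl ester diastereomers of the cycloadduct.
6. C5 by axial protonation anti to C20 (trans-decalone); C6 by dissolving-metal reduction (equatorial OH); C13=C14 from the E-enol triflate with retention.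

Key step: step 4

Remark: β-cyclocitral 1, (−)-menthyl acetoacetate 4 and methyl acetoacetate 15 are taken as commercial.

**Route**

Step 1
Reactants: 1 β-cyclocitral (2,6,6-trimethylcyclohex-1-ene-1-carbaldehyde)
Product: 2 rac-1-(2,6,6-trimethylcyclohex-1-en-1-yl)ethan-1-ol
Conditions: MeMgBr, Et2O, 0 °C to rt; H2O work-up
Reagents that add atoms: methylmagnesium bromide, C[Mg]Br
Why: Grignard 1,2-addition to a non-enolizable aldehyde; the carbinol centre is racemic and is removed in step 2.

Step 2
Reactants: 2 rac-1-(2,6,6-trimethylcyclohex-1-en-1-yl)ethan-1-ol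
Product: 3 1-(2,6,6-trimethylcyclohex-1-en-1-yl)ethan-1-one
Conditions: Dess–Martin periodinane, CH2Cl2, rt
Reagents that add atoms: none
Why: Dess–Martin oxidation of the secondary allylic alcohol to the methyl ketone under neutral conditions that leave the tetrasubstituted alkene in place.

Step 3
Reactants: 3 1-(2,6,6-trimethylcyclohex-1-en-1-yl)ethan-1-one; 4 (1R,2S,5R)-menthyl 3-oxobutanoate
Product: 7 mixed bis-enol silaketal (menthyl (E)-3-silyloxybut-2-enoate joined through Si(i-Pr)2 to the dienol ether of 3), via lithium dienolate 5 (not isolated), via chlorosilyl dienol ether 6 (not isolated)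
Conditions: LiN(i-Pr)2, THF, −78 °C; add to i-Pr2SiCl2 (3 equiv), −78 °C to rt; excess silane removed in vacuo; then 4, Et3N, DMAP (cat.), CH2Cl2, 0 °C to rt
Reagents that add atoms: dichlorodi(propan-2-yl)silane, CC(C)[Si](Cl)(Cl)C(C)C
Why: Kinetic deprotonation of the acetyl methyl group gives the cross-conjugated lithium dienolate, O-silylation with excess dichlorosilane stops at the monochloride, and amine-mediated O-silylation of the β-keto ester (silyl bis-enol ether formation) then gives the unsymmetrical silaketal with the E-enoate (silyloxy trans to the ester), the geometry that chlorosilane/Et3N silylation of β-keto esters normally gives and that step 4 needs.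

Step 4
Reactants: 7 mixed bis-enol silaketal
Product: 8 bridged cycloadduct, (1R,2S,5R)-menthyl (8S,9S,10S)-6,8-[di(propan-2-yl)silanediylbis(oxy)]-12,13,14,15,16-pentanorlabd-5-en-11-oate
Conditions: CH2Cl2 (0.05 M), 12 kbar, 45 °C; then chromatography to remove the diastereomer with the antipodal tricyclic part
Reagents that add atoms: none
Why: Proposed new method: a type 2 intramolecular Diels–Alder reaction in which the 2-silyloxydiene C7=C6–C5=C10 adds suprafacially to the silicon-tethered β-silyloxy enoate C8=C9, so that C7–C8 (nucleophilic diene terminus to enoate β-carbon, leading) and C9–C10 form in one asynchronous step; the closest known reaction type is the type 2 intramolecular Diels–Alder reaction with a disposable three-atom or silyl acetal tether, which has not been shown for a tether made from two enol oxygens nor for a diene terminus as hindered as C10, and pressure is used because it favours the cycloaddition (negative activation volume) over the 1,5-hydrogen shift of the dienol ether that heating would bring. Ring B is closed by the [4+2] cycloaddition across C7 and C10, and the 1,3-dioxa-2-silinane ring C6–O–Si–O–C8–C7 is closed at the same time by the C7–C8 bond, which leaves the C5=C6 silyl enol ether at the bridgehead of a bicyclo[3.3.1]nonene, the normal product of a three-atom tether. C8 is set by the tether: one silicon atom can span O6 and O8 only if O8 is endo, so C17 is exo and ends cis to the inside methyl C20. C9 is set by the E geometry of the enoate, which places C11 on the side of C17 and therefore also cis to C20. C10 follows from the suprafacial addition, but the menthyl group is too remote to choose between the two faces of the diene, so both tricyclic antipodes should form as diastereomers and 8 is taken by chromatography. The step needs 1,3 (meta) regiochemistry, which the tether length enforces and the polarity of both partners supports, and it needs the s-cis diene against the inside methyl, which is the point most likely to fail.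

Step 5
Reactants: 8 bridged cycloadduct (menthyl ester)
Product: 9 (8S,9R,10S)-6,8-[di(propan-2-yl)silanediylbis(oxy)]-12,13,14,15,16-pentanorlabd-5-en-11-ol
Conditions: i-Bu2AlH (3 equiv), CH2Cl2, −78 to 0 °C; aq. potassium sodium tartrate
Reagents that add atoms: none
Why: i-Bu2AlH reduction of the ester to the primary alcohol releases the auxiliary, while the silyl enol ether and the silaketal are inert to hydride at low temperature.

Step 6
Reactants: 9 bridged primary alcohol
Product: 10 (8S,9S,10S)-6,8-[di(propan-2-yl)silanediylbis(oxy)]-12,13,14,15,16-pentanorlabd-5-en-11-al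
Conditions: Dess–Martin periodinane, pyridine, CH2Cl2, 0 °C
Reagents that add atoms: none
Why: Dess–Martin oxidation under pyridine buffering gives the aldehyde without acid that would hydrolyse the bridgehead silyl enol ether.

Step 7
Reactants: 10 bridged aldehyde
Product: 11 (8S,9S,10S)-6,8-[di(propan-2-yl)silanediylbis(oxy)]-13,14,15,16-tetranorlabda-5,11-diene
Conditions: Ph3PCH3Br, KN(SiMe3)2, THF, 0 °C; then 10, −78 to 0 °C
Reagents that add atoms: methyltriphenylphosphonium bromide, C[P+](c1ccccc1)(c1ccccc1)c1ccccc1.[Br-]
Why: Wittig methylenation with the salt-free ylide at low temperature turns the hindered aldehyde into the C11=C12 vinyl group before C9 can epimerize or the β-silyloxy group can be eliminated.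

Step 8
Reactants: 11 bridged vinyl compound
Product: 13 (5R,8S,9S,10S)-8-hydroxy-13,14,15,16-tetranorlabd-11-en-6-one, via enol 12 (not isolated)
Conditions: HF·pyridine, pyridine, THF, 0 °C to rt
Reagents that add atoms: none
Why: HF·pyridine cleaves both Si–O bonds of the silaketal (desilylation), and ketonization of the enol places hydrogen on C5 axially on the face anti to the C10 methyl, which gives the trans-fused decalone, also the thermodynamic C5 epimer.

Step 9
Reactants: 13 hydroxy ketone
Product: 14 (5R,6R,8S,9S,10R)-13,14,15,16-tetranorlabd-11-ene-6,8-diol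
Conditions: Li, NH3(l), THF, t-BuOH, −78 °C; NH4Cl
Reagents that add atoms: none
Why: Dissolving-metal (Li/NH3) reduction of the ketone gives the thermodynamically preferred equatorial C6 alcohol (6-OH cis to H-5 and trans to C20), because an axial C6–O bond would be 1,3-diaxial to the methyl groups on C4, C10 and C8, whereas a hydride reagent would enter from the open equatorial side; the isolated vinyl group is not reduced.

Step 10
Reactants: 15 methyl 3-oxobutanoate
Product: 16 methyl (2E)-3-{[(trifluoromethyl)sulfonyl]oxy}but-2-enoate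
Conditions: (CF3SO2)2O, aq. Me4NOH, hexanes, 5 °C
Reagents that add atoms: trifluoromethanesulfonic anhydride, O=S(=O)(OS(=O)(=O)C(F)(F)F)C(F)(F)F
Why: O-triflation of the β-keto ester with a non-chelating tetramethylammonium counter-ion gives the E-enol triflate (triflate trans to the ester), the geometry needed for the 13E alkene.

Step 11
Reactants: 14 vinyl diol; 16 methyl (2E)-3-{[(trifluoromethyl)sulfonyl]oxy}but-2-enoate
Product: 18 methyl (5R,6R,8S,9S,10R,13E)-6,8-dihydroxylabd-13-en-15-oate (target), via B-alkyl-9-BBN borane 17 (not isolated)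
Conditions: 9-BBN (3 equiv), THF, rt; then 16, Pd(dppf)Cl2 (5 mol %), AsPh3, aq. K3PO4, DMF, rt
Reagents that add atoms: none
Why: Anti-Markovnikov hydroboration of the only alkene with 9-BBN and B-alkyl Suzuki–Miyaura coupling of the resulting borane with the enol triflate forms C12–C13 with retention of the E geometry and tolerates the two free hydroxyl groups.

**Compound list**

1 | β-cyclocitral (2,6,6-trimethylcyclohex-1-ene-1-carbaldehyde) | O=CC1=C(C)CCCC1(C)C | starting material
2 | rac-1-(2,6,6-trimethylcyclohex-1-en-1-yl)ethan-1-ol | CC(O)C1=C(C)CCCC1(C)C | intermediate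
3 | 1-(2,6,6-trimethylcyclohex-1-en-1-yl)ethan-1-one | CC(=O)C1=C(C)CCCC1(C)C | intermediate
4 | (1R,2S,5R)-5-methyl-2-(propan-2-yl)cyclohexyl 3-oxobutanoate ((−)-menthyl acetoacetate) | C[C@@H]1CC[C@H]([C@@H](C1)OC(=O)CC(C)=O)C(C)C | starting material
5 | lithium 1-(2,6,6-trimethylcyclohex-1-en-1-yl)ethen-1-olate (kinetic dienolate of 3; not isolated) | [Li]OC(=C)C1=C(C)CCCC1(C)C | intermediate
6 | chloro{[1-(2,6,6-trimethylcyclohex-1-en-1-yl)ethenyl]oxy}di(propan-2-yl)silane (not isolated) | C=C(O[Si](Cl)(C(C)C)C(C)C)C1=C(C)CCCC1(C)C | intermediate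
7 | (1R,2S,5R)-menthyl (2E)-3-{[di(propan-2-yl)({[1-(2,6,6-trimethylcyclohex-1-en-1-yl)ethenyl]oxy})silyl]oxy}but-2-enoate | C[C@@H]1CC[C@H]([C@@H](C1)OC(=O)/C=C(\C)O[Si](C(C)C)(C(C)C)OC(=C)C2=C(C)CCCC2(C)C)C(C)C | intermediate
8 | (1R,2S,5R)-menthyl (8S,9S,10S)-6,8-[di(propan-2-yl)silanediylbis(oxy)]-12,13,14,15,16-pentanorlabd-5-en-11-oate (C5=C6 enol ether, O6 and O8 bridged by silicon; C17, C20 and C11 on one face of ring B, O8 and H-9 on the other) | C[C@@H]1CC[C@H]([C@@H](C1)OC(=O)[C@H]2[C@]3(C)CCCC(C)(C)C3=C4C[C@]2(C)O[Si](C(C)C)(C(C)C)O4)C(C)C | intermediate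
9 | (8S,9R,10S)-6,8-[di(propan-2-yl)silanediylbis(oxy)]-12,13,14,15,16-pentanorlabd-5-en-11-ol | OC[C@H]1[C@]2(C)CCCC(C)(C)C2=C3C[C@]1(C)O[Si](C(C)C)(C(C)C)O3 | intermediate
10 | (8S,9S,10S)-6,8-[di(propan-2-yl)silanediylbis(oxy)]-12,13,14,15,16-pentanorlabd-5-en-11-al | O=C[C@H]1[C@]2(C)CCCC(C)(C)C2=C3C[C@]1(C)O[Si](C(C)C)(C(C)C)O3 | intermediate
11 | (8S,9S,10S)-6,8-[di(propan-2-yl)silanediylbis(oxy)]-13,14,15,16-tetranorlabda-5,11-diene | C=C[C@H]1[C@]2(C)CCCC(C)(C)C2=C3C[C@]1(C)O[Si](C(C)C)(C(C)C)O3 | intermediate
12 | (8S,9S,10S)-13,14,15,16-tetranorlabda-5,11-diene-6,8-diol (C5=C6 enol; not isolated) | C=C[C@H]1[C@]2(C)CCCC(C)(C)C2=C(O)C[C@]1(C)O | intermediate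
13 | (5R,8S,9S,10S)-8-hydroxy-13,14,15,16-tetranorlabd-11-en-6-one (trans-decalone, 8-OH equatorial, C17 axial) | C=C[C@H]1[C@]2(C)CCCC(C)(C)[C@H]2C(=O)C[C@]1(C)O | intermediate
14 | (5R,6R,8S,9S,10R)-13,14,15,16-tetranorlabd-11-ene-6,8-diol | C=C[C@H]1[C@]2(C)CCCC(C)(C)[C@H]2[C@H](O)C[C@]1(C)O | intermediate
15 | methyl 3-oxobutanoate (methyl acetoacetate) | COC(=O)CC(C)=O | starting material
16 | methyl (2E)-3-{[(trifluoromethyl)sulfonyl]oxy}but-2-enoate | COC(=O)/C=C(\C)OS(=O)(=O)C(F)(F)F | intermediate
17 | 9-[(5R,6R,8S,9S,10R)-6,8-dihydroxy-13,14,15,16-tetranorlabdan-12-yl]-9-borabicyclo[3.3.1]nonane (not isolated) | C1CCC2CCCC1B2CC[C@H]3[C@]4(C)CCCC(C)(C)[C@H]4[C@H](O)C[C@]3(C)O | intermediate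
18 | methyl (5R,6R,8S,9S,10R,13E)-6,8-dihydroxylabd-13-en-15-oate, i.e. methyl (2E)-5-[(1S,2S,4R,4aR,8aR)-2,4-dihydroxy-2,5,5,8a-tetramethyldecahydronaphthalen-1-yl]-3-methylpent-2-enoate | COC(=O)/C=C(\C)CC[C@H]1[C@]2(C)CCCC(C)(C)[C@H]2[C@H](O)C[C@]1(C)O | target

**Step count and risks**

Total step count: 11. Longest linear sequence: 10 steps (steps 1 to 9 and step 11, from β-cyclocitral).

Steps most likely to fail:

Step 4 (the step that carries the label). The dienol ether may not reach the s-cis form against the inside C20 methyl, so that no cycloaddition takes place or only the first C–C bond forms without closure at the fully substituted C10. The bis-enol silane may also redistribute, or the two diastereomeric adducts may not separate. The fallback uses known reactions only: an untethered Diels–Alder reaction of a 2-silyloxydiene with an allenic ester, followed by late hydration at C8. It sets out from ketone 3 and comes back to the route at hydroxy ketone 13. Ketone 3 with t-BuMe2SiOSO2CF3 and Et3N should give the tert-butyldimethylsilyl dienol ether F1. Its thermal Diels–Alder reaction in toluene at 110 °C with (1R,2S,5R)-menthyl buta-2,3-dienoate F2 (from (−)-menthol and buta-2,3-dienoic acid by carbodiimide coupling) should give, after separation of diastereomers, the cycloadduct F3. In F3 the central allene carbon has become C8 with an exocyclic C8=C17 methylene group, C9 carries the ester and C5=C6 is a silyl enol ether. i-Bu2AlH should give the primary alcohol F4, Dess–Martin oxidation the aldehyde F5, Wittig methylenation the triene F6, and HF·pyridine the trans-fused ketone F7. Mukaiyama hydration (Co(acac)2, PhSiH3, O2) should take the 1,1-disubstituted C8=C17 alkene before the vinyl group and deliver oxygen to the face of C8 anti to C20, which gives 13.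

Step 3. The lithium dienolate may displace both chlorides of the dichlorosilane, the mixed silane may redistribute when the second enol is added, and the enoate geometry may not come out uniform. The fallback reverses the order and replaces the lithium enolate by soft enolization with a silyl bis-triflate. It sets out from acetoacetate 4 and comes back at silaketal 7. Compound 4 with i-Pr2Si(OSO2CF3)2 (1 equiv) and Et3N in CH2Cl2 at −78 °C should give the E-enol silyl triflate F8. Ketone 3 and more Et3N are then added, and enolization of the methyl ketone by the remaining Si–O triflate bond should give 7.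

Step 9. The ketyl may be protonated from the open equatorial side, giving the axial C6 alcohol, and ring B may open by retro-aldol cleavage through the C8 alkoxide in the basic medium. The fallback sets the carbinol by equilibration of the alcohol instead of by reduction under thermodynamic control. It sets out from ketone 13 and comes back at diol 14. NaBH4 in MeOH at 0 °C should attack C6 from the equatorial side and give the axial 6-epimer F9. Equilibration under Meerwein–Ponndorf–Verley/Oppenauer conditions (Al(O-i-Pr)3, i-PrOH, a little acetone, toluene, 80 °C) should then convert F9 into 14, because the axial hydroxyl is 1,3-diaxial to three methyl groups.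

Further compounds
F1 | step 4 | tert-butyl(dimethyl){[1-(2,6,6-trimethylcyclohex-1-en-1-yl)ethenyl]oxy}silane | C=C(O[Si](C)(C)C(C)(C)C)C1=C(C)CCCC1(C)C
F2 | step 4 | (1R,2S,5R)-menthyl buta-2,3-dienoate | C[C@@H]1CC[C@H]([C@@H](C1)OC(=O)C=C=C)C(C)C
F3 | step 4 | (1R,2S,5R)-menthyl 6-(tert-butyldimethylsilyloxy)-12,13,14,15,16-pentanorlabda-5,8(17)-dien-11-oate (C9 and C10 configured as in 13) | C[C@@H]1CC[C@H]([C@@H](C1)OC(=O)[C@H]2[C@]3(C)CCCC(C)(C)C3=C(O[Si](C)(C)C(C)(C)C)CC2=C)C(C)C
F4 | step 4 | 6-(tert-butyldimethylsilyloxy)-12,13,14,15,16-pentanorlabda-5,8(17)-dien-11-ol (C9 and C10 as in 13) | OC[C@H]1[C@]2(C)CCCC(C)(C)C2=C(O[Si](C)(C)C(C)(C)C)CC1=C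
F5 | step 4 | 6-(tert-butyldimethylsilyloxy)-12,13,14,15,16-pentanorlabda-5,8(17)-dien-11-al (C9 and C10 as in 13) | O=C[C@H]1[C@]2(C)CCCC(C)(C)C2=C(O[Si](C)(C)C(C)(C)C)CC1=C
F6 | step 4 | 6-(tert-butyldimethylsilyloxy)-13,14,15,16-tetranorlabda-5,8(17),11-triene (C9 and C10 as in 13) | C=C[C@H]1[C@]2(C)CCCC(C)(C)C2=C(O[Si](C)(C)C(C)(C)C)CC1=C
F7 | step 4 | 13,14,15,16-tetranorlabda-8(17),11-dien-6-one (trans-fused; C5, C9 and C10 as in 13) | C=C[C@H]1[C@]2(C)CCCC(C)(C)[C@H]2C(=O)CC1=C
F8 | step 3 | (1R,2S,5R)-menthyl (2E)-3-({di(propan-2-yl)[(trifluoromethanesulfonyl)oxy]silyl}oxy)but-2-enoate | C[C@@H]1CC[C@H]([C@@H](C1)OC(=O)/C=C(\C)O[Si](OS(=O)(=O)C(F)(F)F)(C(C)C)C(C)C)C(C)C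
F9 | step 9 | (5R,6S,8S,9S,10R)-13,14,15,16-tetranorlabd-11-ene-6,8-diol (axial 6-epimer of 14) | C=C[C@H]1[C@]2(C)CCCC(C)(C)[C@H]2[C@@H](O)C[C@]1(C)O
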